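**Strategy.** Everything rests on closing rings A and B around a vicinal dichloride that is already in place. A linear trienone carrying the (R,R)-syn-C2/C3 dichloride (one organocatalytic chlorination, one substrate-controlled addition, one invertive substitution) undergoes a metal-hydride hydrogen-atom-transfer (MHAT) radical bicyclisation: the C4 radical forms C4–C5, the C10 radical forms C9–C10 onto a γ-oxo-enoate. One operation gives the trans-decalin with the diequatorial 2α,3β-dichloride flanking the C4 gem-dimethyl carbon, the C10 quaternary methyl, C5, C9, a C8 ketone and the C11–C12 ester arm. The feature exploited is ring A's trans-diequatorial C2/C3 dichloride, which dictates the chair of ring closure. The precursor is made from geranylacetone.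

Key step: step 8

Remark: labdane numbering is used (ring A = C1–C5, C10; ring B = C5–C10; C18/C19 = gem-dimethyl on C4; C20 = methyl on C10; C17 = exocyclic methylene on C8; side chain C11–C16 from C9; α = below, β = above). The target is 7β-acetoxy-2α,3β-dichloro-(12S)-hydroxy, (13R), 5α-H, 9α-H, 10β-CH3.

Assumption: (2S,5S)-2,5-diphenylpyrrolidine is taken to deliver the (R)-α-chloro aldehyde; if the sense is the opposite, its antipode is used.

Step 1
Reactants: 1 (E)-geranylacetone
Product: 3 racemic (5E)-9,10-epoxy-6,10-dimethylundec-5-en-2-one, via bromohydrin 2 (not isolated)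
Conditions: NBS, THF/H2O 3:1, 0 °C; then K2CO3, MeOH, rt
Reagents that add atoms: water, O
Why: Terminal-selective bromohydrin formation in aqueous THF followed by Williamson-type closure should give the terminal epoxide; its stereocenter is racemic and is excised in step 2.

Step 2
Reactants: 3 racemic (5E)-9,10-epoxy-6,10-dimethylundec-5-en-2-one
Product: 4 (E)-4-methyl-8-oxonon-4-enal
Conditions: H5IO6, THF/Et2O, 0 °C
Reagents that add atoms: none
Why: Periodic acid hydrolyses the trisubstituted epoxide in situ and cleaves the glycol (Malaprade cleavage), releasing acetone; the ketone and the trisubstituted alkene are inert.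

Step 3
Reactants: 4 (E)-4-methyl-8-oxonon-4-enal
Product: 5 (2R,4E)-2-chloro-4-methyl-8-oxonon-4-enal
Conditions: NCS, (2S,5S)-2,5-diphenylpyrrolidine (10 mol%), CH2Cl2, 0 °C to rt; used crude
Reagents that add atoms: N-chlorosuccinimide, O=C1CCC(=O)N1Cl
Why: Enamine-catalysed asymmetric α-chlorination, in which the C2-symmetric amine shields one enamine face and sets the C2 chloride (R); only the aldehyde forms an enamine with the hindered amine, so the methyl ketone is untouched.

Step 4
Reactants: 5 (2R,4E)-2-chloro-4-methyl-8-oxonon-4-enal; 6 isopropenylmagnesium bromide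
Product: 7 (5E,8R,9S)-8-chloro-9-hydroxy-6,10-dimethylundeca-5,10-dien-2-one
Conditions: THF, −78 °C, slow addition of 6 (1.1 equiv); cold aqueous quench
Reagents that add atoms: none
Why: Grignard addition to the much more electrophilic α-chloro aldehyde (the dialkyl ketone reacts far more slowly at −78 °C) under Cornforth/polar Felkin–Anh control should give the 1,2-anti chlorohydrin, setting the C3 carbinol (S).

Step 5
Reactants: 7 (5E,8R,9S)-8-chloro-9-hydroxy-6,10-dimethylundeca-5,10-dien-2-one
Product: 8 (5E,8R,9R)-8,9-dichloro-6,10-dimethylundeca-5,10-dien-2-one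
Conditions: PPh3, hexachloroacetone, CH2Cl2, −20 to 0 °C
Reagents that add atoms: hexachloroacetone, ClC(Cl)(Cl)C(=O)C(Cl)(Cl)Cl
Why: Appel-type chlorination with PPh3/hexachloroacetone substitutes secondary allylic alcohols by SN2 with inversion and without allylic transposition, turning the anti chlorohydrin into the syn (R,R) dichloride (C3 set).

Step 6
Reactants: 8 (5E,8R,9R)-8,9-dichloro-6,10-dimethylundeca-5,10-dien-2-one; 9 methyl glyoxylate
Product: 10 methyl (7E,10R,11R)-10,11-dichloro-2-hydroxy-8,12-dimethyl-4-oxotrideca-7,12-dienoate (C2 epimers)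
Conditions: Bu2BOTf, iPr2NEt, CH2Cl2, −78 °C; then 9; pH 7 buffer, MeOH, H2O2, 0 °C
Reagents that add atoms: none
Why: Boron-mediated aldol addition in which Bu2BOTf/iPr2NEt enolises the methyl ketone on the methyl side without strong base, so the alkyl chlorides are safe; the new carbinol centre is removed in step 7.

Step 7
Reactants: 10 methyl (7E,10R,11R)-10,11-dichloro-2-hydroxy-8,12-dimethyl-4-oxotrideca-7,12-dienoate
Product: 11 methyl (2E,7E,10R,11R)-10,11-dichloro-8,12-dimethyl-4-oxotrideca-2,7,12-trienoate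
Conditions: MsCl, Et3N, CH2Cl2, 0 °C to rt
Reagents that add atoms: none
Why: Mesylation and E1cB elimination of the β-mesyloxy ketone should give the conjugated (E)-4-oxo-2-enoate, the thermodynamic geometry.

Step 8
Reactants: 11 methyl (2E,7E,10R,11R)-10,11-dichloro-8,12-dimethyl-4-oxotrideca-2,7,12-trienoate
Product: 12 methyl 2α,3β-dichloro-8-oxo-13,14,15,16,17-pentanorlabdan-12-oate (trans-decalin; 5α-H, 9α-H, 10β-CH3)
Conditions: Fe(acac)3 (0.5 equiv), PhSiH3 (2.5 equiv), EtOH/(CH2OH)2 5:1, 0.01 M, 40 °C
Reagents that add atoms: none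
Why: An iron hydride formed from Fe(acac)3/PhSiH3/EtOH transfers a hydrogen atom to the terminal CH2 of the isopropenyl group (Markovnikov MHAT), the C4 tertiary radical adds 6-endo-trig to C5 of the C5=C10 alkene to close ring A, the resulting C10 tertiary radical adds 6-exo-trig to C9 of the γ-oxo-enoate (Giese addition) to close ring B, and the C11 α-ester radical is reduced by Fe(II) and protonated by ethanol. The closest known reaction type is the MHAT-initiated reductive olefin coupling used for radical polyene bicyclisations that end on an unsaturated carbonyl. Ring A closes through a chair in which the syn C2/C3 chlorides are both equatorial (the flipped chair would make both axial, one against the axial C4 methyl), which fixes the face of C5 that is attacked and hence C5–H as α. The E geometry of C5=C10 and a chair–chair arrangement give the trans ring fusion with the C10 methyl axial (β), and C9, being α to the C8 ketone, settles with its CH2CO2Me arm equatorial (β) kinetically or by enolisation. The step needs hydrogen-atom transfer at the isopropenyl group and not at the trisubstituted alkene or the enoate; this is secured by the accessibility of the terminal =CH2 and the low reactivity of electron-poor alkenes toward the iron hydride, with high dilution favouring the intramolecular cascade. Loss of chlorine from the β-chloro C4 radical is endothermic and should be slower than 6-endo closure.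

Step 9
Reactants: 12 methyl 2α,3β-dichloro-8-oxo-13,14,15,16,17-pentanorlabdan-12-oate
Product: 13 methyl 2α,3β-dichloro-13,14,15,16-tetranorlabd-8(17)-en-12-oate
Conditions: Ph3PCH3Br, KHMDS, THF, 0 °C to rt
Reagents that add atoms: methyltriphenylphosphonium bromide, C[P+](c1ccccc1)(c1ccccc1)c1ccccc1.[Br-]
Why: Wittig methylenation of the ring ketone is faster than attack on the ester, the trans-diequatorial dichloride has no antiperiplanar hydrogen for E2, and any C9 epimerisation returns to the equatorial arm.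

Step 10
Reactants: 13 methyl 2α,3β-dichloro-13,14,15,16-tetranorlabd-8(17)-en-12-oate
Product: 14 methyl 2α,3β-dichloro-7α-hydroxy-13,14,15,16-tetranorlabd-8(17)-en-12-oate
Conditions: SeO2 (0.5 equiv), t-BuOOH, CH2Cl2, rt
Reagents that add atoms: tert-butyl hydroperoxide (terminal oxygen source, via SeO2), CC(C)(C)OO
Why: Selenium dioxide allylic oxidation (ene reaction then [2,3]-shift) should occur at the ring methylene C7 and not at the tertiary C9–H; the alcohol is expected axial (α) and is corrected in steps 11–12.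

Step 11
Reactants: 14 methyl 2α,3β-dichloro-7α-hydroxy-13,14,15,16-tetranorlabd-8(17)-en-12-oate
Product: 15 methyl 2α,3β-dichloro-7-oxo-13,14,15,16-tetranorlabd-8(17)-en-12-oate
Conditions: Dess–Martin periodinane, NaHCO3, CH2Cl2, 0 °C; used without chromatography
Reagents that add atoms: none
Why: Dess–Martin oxidation of the allylic alcohol under buffered, non-basic conditions should give the exocyclic enone without isomerisation to the endocyclic enone.

Step 12
Reactants: 15 methyl 2α,3β-dichloro-7-oxo-13,14,15,16-tetranorlabd-8(17)-en-12-oate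
Product: 16 methyl 2α,3β-dichloro-7β-hydroxy-13,14,15,16-tetranorlabd-8(17)-en-12-oate
Conditions: NaBH4, CeCl3·7H2O, MeOH, −78 °C
Reagents that add atoms: none
Why: Luche 1,2-reduction with axial hydride delivery from the α-face of the ring B chair should give the equatorial 7β-alcohol (C7 set); the ester is not reduced.

Step 13
Reactants: 16 methyl 2α,3β-dichloro-7β-hydroxy-13,14,15,16-tetranorlabd-8(17)-en-12-oate
Product: 17 2α,3β-dichloro-7β-hydroxy-13,14,15,16-tetranorlabd-8(17)-en-12-al
Conditions: DIBAL-H (2.2 equiv), CH2Cl2, −78 °C; Rochelle salt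
Reagents that add atoms: none
Why: Partial reduction of the methyl ester through the stable tetrahedral aluminate at −78 °C (the first equivalent is consumed by the C7 hydroxyl) should stop at the aldehyde.

Step 14
Reactants: 17 2α,3β-dichloro-7β-hydroxy-13,14,15,16-tetranorlabd-8(17)-en-12-al
Product: 18 7β-acetoxy-2α,3β-dichloro-13,14,15,16-tetranorlabd-8(17)-en-12-al
Conditions: Ac2O, pyridine, DMAP (cat.), CH2Cl2, 0 °C
Reagents that add atoms: acetic anhydride, CC(=O)OC(C)=O
Why: DMAP-catalysed acetylation of the secondary allylic alcohol; the aldehyde is inert.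

Step 15
Reactants: 19 3-cyanopropanoic acid; 20 (R)-4-benzyloxazolidin-2-one
Product: 21 (R)-4-benzyl-3-(3-cyanopropanoyl)oxazolidin-2-one
Conditions: 19, PivCl, Et3N, THF, −20 °C; then 20, LiCl, rt
Reagents that add atoms: none
Why: N-Acylation of the oxazolidinone through the mixed pivalic anhydride; no new stereocenter.

Step 16
Reactants: 18 7β-acetoxy-2α,3β-dichloro-13,14,15,16-tetranorlabd-8(17)-en-12-al; 21 (R)-4-benzyl-3-(3-cyanopropanoyl)oxazolidin-2-one
Product: 22 (4R)-4-benzyl-3-[(12S,13R)-7β-acetoxy-2α,3β-dichloro-12-hydroxy-15-nitrilolabd-8(17)-en-16-oyl]oxazolidin-2-one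
Conditions: 21, Bu2BOTf, iPr2NEt, CH2Cl2, −78 to 0 °C; then 18, −78 to 0 °C; pH 7 buffer, MeOH, H2O2
Reagents that add atoms: none
Why: Evans syn-aldol, in which the Z-boron enolate (formed α to the imide, not α to the nitrile) reacts through a Zimmerman–Traxler chair under control of the (R)-auxiliary, setting C12 (S) and C13 (R).

Step 17
Reactants: 22 (4R)-4-benzyl-3-[(12S,13R)-7β-acetoxy-2α,3β-dichloro-12-hydroxy-15-nitrilolabd-8(17)-en-16-oyl]oxazolidin-2-one
Product: 24 haterumaimide A, via primary amide 23 (not isolated)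
Conditions: [PtH{(PMe2O)2H}(PMe2OH)] (5 mol%), EtOH/H2O 4:1, 70 °C; then DBU (0.2 equiv), THF, 0 °C
Reagents that add atoms: water, O
Why: Neutral platinum-catalysed nitrile hydration gives the primary amide, whose nitrogen then attacks the activated N-acyl oxazolidinone carbonyl (5-exo-trig acyl transfer) to close the succinimide and release the auxiliary; the acetate and C13 should survive the mild base.

**Compound list**

1 | (E)-geranylacetone, (5E)-6,10-dimethylundeca-5,9-dien-2-one | CC(C)=CCC/C(C)=C/CCC(C)=O | starting material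
2 | (5E)-9-bromo-10-hydroxy-6,10-dimethylundec-5-en-2-one (racemic) | CC(C)(O)C(Br)CC/C(C)=C/CCC(C)=O | intermediate (not isolated)
3 | (5E)-9,10-epoxy-6,10-dimethylundec-5-en-2-one (racemic) | CC1(C)OC1CC/C(C)=C/CCC(C)=O | intermediate
4 | (E)-4-methyl-8-oxonon-4-enal | O=CCC/C(C)=C/CCC(C)=O | intermediate
5 | (2R,4E)-2-chloro-4-methyl-8-oxonon-4-enal | O=C[C@H](Cl)C/C(C)=C/CCC(C)=O | intermediate
6 | isopropenylmagnesium bromide | C=C(C)[Mg]Br | starting material
7 | (5E,8R,9S)-8-chloro-9-hydroxy-6,10-dimethylundeca-5,10-dien-2-one | C=C(C)[C@H](O)[C@H](Cl)C/C(C)=C/CCC(C)=O | intermediate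
8 | (5E,8R,9R)-8,9-dichloro-6,10-dimethylundeca-5,10-dien-2-one | C=C(C)[C@@H](Cl)[C@H](Cl)C/C(C)=C/CCC(C)=O | intermediate
9 | methyl glyoxylate | O=CC(=O)OC | starting material
10 | methyl (7E,10R,11R)-10,11-dichloro-2-hydroxy-8,12-dimethyl-4-oxotrideca-7,12-dienoate (C2 epimers) | C=C(C)[C@@H](Cl)[C@H](Cl)C/C(C)=C/CCC(=O)CC(O)C(=O)OC | intermediate
11 | methyl (2E,7E,10R,11R)-10,11-dichloro-8,12-dimethyl-4-oxotrideca-2,7,12-trienoate | C=C(C)[C@@H](Cl)[C@H](Cl)C/C(C)=C/CCC(=O)/C=C/C(=O)OC | intermediate
12 | methyl 2α,3β-dichloro-8-oxo-13,14,15,16,17-pentanorlabdan-12-oate | O=C1CC[C@H]2C(C)(C)[C@@H](Cl)[C@H](Cl)C[C@]2(C)[C@H]1CC(=O)OC | intermediate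
13 | methyl 2α,3β-dichloro-13,14,15,16-tetranorlabd-8(17)-en-12-oate | C=C1CC[C@H]2C(C)(C)[C@@H](Cl)[C@H](Cl)C[C@]2(C)[C@H]1CC(=O)OC | intermediate
14 | methyl 2α,3β-dichloro-7α-hydroxy-13,14,15,16-tetranorlabd-8(17)-en-12-oate | C=C1[C@H](O)C[C@H]2C(C)(C)[C@@H](Cl)[C@H](Cl)C[C@]2(C)[C@H]1CC(=O)OC | intermediate
15 | methyl 2α,3β-dichloro-7-oxo-13,14,15,16-tetranorlabd-8(17)-en-12-oate | C=C1C(=O)C[C@H]2C(C)(C)[C@@H](Cl)[C@H](Cl)C[C@]2(C)[C@H]1CC(=O)OC | intermediate
16 | methyl 2α,3β-dichloro-7β-hydroxy-13,14,15,16-tetranorlabd-8(17)-en-12-oate | C=C1[C@@H](O)C[C@H]2C(C)(C)[C@@H](Cl)[C@H](Cl)C[C@]2(C)[C@H]1CC(=O)OC | intermediate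
17 | 2α,3β-dichloro-7β-hydroxy-13,14,15,16-tetranorlabd-8(17)-en-12-al | C=C1[C@@H](O)C[C@H]2C(C)(C)[C@@H](Cl)[C@H](Cl)C[C@]2(C)[C@H]1CC=O | intermediate
18 | 7β-acetoxy-2α,3β-dichloro-13,14,15,16-tetranorlabd-8(17)-en-12-al | C=C1[C@@H](OC(C)=O)C[C@H]2C(C)(C)[C@@H](Cl)[C@H](Cl)C[C@]2(C)[C@H]1CC=O | intermediate
19 | 3-cyanopropanoic acid | N#CCCC(=O)O | starting material
20 | (R)-4-benzyloxazolidin-2-one | O=C1OC[C@@H](Cc2ccccc2)N1 | starting material
21 | (R)-4-benzyl-3-(3-cyanopropanoyl)oxazolidin-2-one | N#CCCC(=O)N1C(=O)OC[C@H]1Cc1ccccc1 | intermediate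
22 | (4R)-4-benzyl-3-[(12S,13R)-7β-acetoxy-2α,3β-dichloro-12-hydroxy-15-nitrilolabd-8(17)-en-16-oyl]oxazolidin-2-one | C=C1[C@@H](OC(C)=O)C[C@H]2C(C)(C)[C@@H](Cl)[C@H](Cl)C[C@]2(C)[C@H]1C[C@H](O)[C@H](C(=O)N3C(=O)OC[C@H]3Cc4ccccc4)CC#N | intermediate
23 | primary amide of 22 (C15 carboxamide in place of the nitrile) | C=C1[C@@H](OC(C)=O)C[C@H]2C(C)(C)[C@@H](Cl)[C@H](Cl)C[C@]2(C)[C@H]1C[C@H](O)[C@H](C(=O)N3C(=O)OC[C@H]3Cc4ccccc4)CC(N)=O | intermediate (not isolated)
24 | haterumaimide A | C=C1[C@@H](OC(C)=O)C[C@H]2C(C)(C)[C@@H](Cl)[C@H](Cl)C[C@]2(C)[C@H]1C[C@H](O)[C@H]1CC(=O)NC1=O | target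

**Step count and risks**

Total steps: 17. Longest linear sequence: 16 (steps 1–14, 16, 17).

Step 8. Hydrogen-atom transfer may fail to discriminate between the chlorine-deactivated isopropenyl group, the C5=C10 alkene and the enoate, so that mono-cyclised or merely reduced material would form. The fallback makes the C4 radical from a site-defined C–O precursor with no hydride present. It sets out from 8: Mukaiyama hydration (Co(acac)2, PhSiH3, O2) of the 1,1-disubstituted alkene should give the tertiary alcohol (5E,8R,9R)-8,9-dichloro-10-hydroxy-6,10-dimethylundec-5-en-2-one F1, and any regioisomer can be removed at this stage. Boron aldol addition to 9 should give methyl (7E,10R,11R)-10,11-dichloro-2,12-dihydroxy-8,12-dimethyl-4-oxotridec-7-enoate F2, and MsCl/Et3N its enoate methyl (2E,7E,10R,11R)-10,11-dichloro-12-hydroxy-8,12-dimethyl-4-oxotrideca-2,7-dienoate F3. Methyl chlorooxoacetate (Et3N, DMAP) acylates the tertiary alcohol to methyl (2E,7E,10R,11R)-10,11-dichloro-12-(2-methoxy-2-oxoacetoxy)-8,12-dimethyl-4-oxotrideca-2,7-dienoate F4, and one equivalent of CsOH gives the caesium salt of the oxalic acid half-ester of F3 F5. Visible-light photoredox oxidation (Ir[dF(CF3)ppy]2(dtbbpy)PF6, DME/DMF/H2O) releases two CO2 and the C4 radical; the same 6-endo/6-exo cascade, ended by reduction and protonation at C11, comes back to the route at 12.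

Step 5. The activated allylic oxygen may be displaced with allylic transposition (SN2′) or with retention through participation of the neighbouring chlorine, which would erode the syn-dichloride. The fallback makes both C–Cl bonds from an epoxide and sets out from 7. K2CO3 in MeOH closes the anti chlorohydrin (inversion at C2) to the trans vinyl epoxide (5E)-6-methyl-7-[(2S,3S)-3-(prop-1-en-2-yl)oxiran-2-yl]hept-5-en-2-one F6. Epoxide deoxydichlorination (Ph3P, NCS, CH2Cl2) inverts both carbons, so C2 is inverted twice and C3 once, and the sequence comes back to the route at 8. No chlorine flanks the allylic carbon at the moment it is substituted.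

Step 17. Under the basic ring closure the β-hydroxy imide may undergo retro-aldol cleavage, C13 epimerisation or acetate loss before the amide nitrogen has displaced the auxiliary. The fallback removes the auxiliary first and closes the imide by acid activation; it sets out from 22. LiOH/H2O2 (THF/H2O, 0 °C) should give (12S,13R)-7β-acetoxy-2α,3β-dichloro-12-hydroxy-15-nitrilolabd-8(17)-en-16-oic acid F7; platinum-catalysed hydration of the nitrile gives the succinamic acid (12S,13R)-7β-acetoxy-2α,3β-dichloro-12-hydroxy-15-amino-15-oxolabd-8(17)-en-16-oic acid F8; cyclodehydration (CDI, THF) closes the succinimide and comes back to the route at 24.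

Further compounds
F1 | step 8 | (5E,8R,9R)-8,9-dichloro-10-hydroxy-6,10-dimethylundec-5-en-2-one | CC(C)(O)[C@@H](Cl)[C@H](Cl)C/C(C)=C/CCC(C)=O
F2 | step 8 | methyl (7E,10R,11R)-10,11-dichloro-2,12-dihydroxy-8,12-dimethyl-4-oxotridec-7-enoate | CC(C)(O)[C@@H](Cl)[C@H](Cl)C/C(C)=C/CCC(=O)CC(O)C(=O)OC
F3 | step 8 | methyl (2E,7E,10R,11R)-10,11-dichloro-12-hydroxy-8,12-dimethyl-4-oxotrideca-2,7-dienoate | CC(C)(O)[C@@H](Cl)[C@H](Cl)C/C(C)=C/CCC(=O)/C=C/C(=O)OC
F4 | step 8 | methyl (2E,7E,10R,11R)-10,11-dichloro-12-(2-methoxy-2-oxoacetoxy)-8,12-dimethyl-4-oxotrideca-2,7-dienoate | COC(=O)C(=O)OC(C)(C)[C@@H](Cl)[C@H](Cl)C/C(C)=C/CCC(=O)/C=C/C(=O)OC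
F5 | step 8 | caesium salt of the oxalic acid half-ester of F3 | [Cs+].[O-]C(=O)C(=O)OC(C)(C)[C@@H](Cl)[C@H](Cl)C/C(C)=C/CCC(=O)/C=C/C(=O)OC
F6 | step 5 | (5E)-6-methyl-7-[(2S,3S)-3-(prop-1-en-2-yl)oxiran-2-yl]hept-5-en-2-one | C=C(C)[C@@H]1O[C@H]1C/C(C)=C/CCC(C)=O
F7 | step 17 | (12S,13R)-7β-acetoxy-2α,3β-dichloro-12-hydroxy-15-nitrilolabd-8(17)-en-16-oic acid | C=C1[C@@H](OC(C)=O)C[C@H]2C(C)(C)[C@@H](Cl)[C@H](Cl)C[C@]2(C)[C@H]1C[C@H](O)[C@H](C(=O)O)CC#N
F8 | step 17 | (12S,13R)-7β-acetoxy-2α,3β-dichloro-12-hydroxy-15-amino-15-oxolabd-8(17)-en-16-oic acid | C=C1[C@@H](OC(C)=O)C[C@H]2C(C)(C)[C@@H](Cl)[C@H](Cl)C[C@]2(C)[C@H]1C[C@H](O)[C@H](C(=O)O)CC(N)=O
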